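**Retrosynthetic overview**

- The target is a 2,2-dimethyl-2H-chromene on a fully substituted phloroglucinol ring (C5-OH, C6 3-hydroxybenzoyl, C7-OH, C8 prenyl). The strategy rests on the pyran oxygen O1 sitting on C8a, para to the benzoyl-bearing C6, and on C4a being the only ring carbon still free once C8 carries the prenyl group.
- Last disconnection: methanolysis of three aryl esters (pivalate on the 3'-oxygen, acetates on the C5 and C7 oxygens).
- Key disconnection: the pyran ring (new C4a–C4 bond, O1–C2 re-formed) from an aryl 1,1-dimethylpropargyl ether by propargyl Claisen shift, 1,5-hydrogen shift and oxa-6π electrocyclisation.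
- The precursor comes from phloroglucinol by Friedel–Crafts aroylation with 3-(pivaloyloxy)benzoyl chloride, mono-C-prenylation, copper-catalysed O-propargylation of the hydroxyl para to the ketone, and diacetylation.
- Ring order: both benzene rings come from the starting materials; the pyran ring is the only ring formed (step 7).

Key step: step 7

Remark on the chemistry: an aryl silyl ether is not expected to survive AlCl3 or DBU, so the 3'-oxygen is carried as a pivalate. The two hydroxyls ortho to the ketone are acetylated before thermolysis, because a free hydroxyl next to the allene could also deliver the hydrogen and close the isomeric pyran.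

**Route**

Step 1
Reactants: 1 3-hydroxybenzoic acid
Product: 2 3-(pivaloyloxy)benzoic acid
Conditions: PivCl (1.1 equiv), NaOH (2.1 equiv), H2O/THF, 0 °C; then 1 M HCl
Reagents that add atoms: pivaloyl chloride, CC(C)(C)C(=O)Cl
Why: Schotten–Baumann O-acylation, in which the phenoxide of the dianion is the stronger nucleophile and takes the hindered acyl chloride, and acidification returns the free carboxylic acid.

Step 2
Reactants: 2 3-(pivaloyloxy)benzoic acid
Product: 3 3-(pivaloyloxy)benzoyl chloride
Conditions: (COCl)2, DMF (cat.), CH2Cl2, 0 °C to rt; concentrated and used crude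
Reagents that add atoms: oxalyl chloride, ClC(=O)C(Cl)=O
Why: Vilsmeier-type activation converts the acid into the acid chloride under conditions that should leave the hindered aryl ester untouched.

Step 3
Reactants: 3 3-(pivaloyloxy)benzoyl chloride; 4 phloroglucinol
Product: 5 3-(2,4,6-trihydroxybenzoyl)phenyl pivalate
Conditions: AlCl3 (4 equiv), PhNO2, 0 °C to rt; then ice/1 M HCl
Reagents that add atoms: none
Why: Friedel–Crafts C-aroylation of the threefold symmetric, very electron-rich phloroglucinol ring, where every ring carbon gives the same 2,4,6-trihydroxybenzophenone, the new ketone deactivates the ring towards a second acylation, and the aryl pivalate should not ionise with AlCl3 at room temperature.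

Step 4
Reactants: 5 3-(2,4,6-trihydroxybenzoyl)phenyl pivalate; 6 prenyl bromide
Product: 7 3-[2,4,6-trihydroxy-3-(3-methylbut-2-enyl)benzoyl]phenyl pivalate
Conditions: DBU (1.0 equiv), prenyl bromide (0.95 equiv), THF, 0 °C to rt
Reagents that add atoms: none
Why: Phenoxide C-alkylation of an acylphloroglucinol, whose DBU salt is an ambident vinylogous carboxylate that takes an allylic bromide at ring carbon by SN2 attack and rearomatises; the two free ring carbons are equivalent, and a slight deficit of bromide should limit double prenylation.

Step 5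
Reactants: 7 3-[2,4,6-trihydroxy-3-(3-methylbut-2-enyl)benzoyl]phenyl pivalate; 8 3-chloro-3-methylbut-1-yne
Product: 9 3-[2,6-dihydroxy-4-(2-methylbut-3-yn-2-yloxy)-3-(3-methylbut-2-enyl)benzoyl]phenyl pivalate
Conditions: CuCl2·2H2O (cat.), DBU (1.2 equiv), 8 (1.2 equiv), MeCN, 0 °C
Reagents that add atoms: none
Why: Copper-catalysed propargylic etherification (copper acetylide, loss of chloride, phenoxide capture at the tertiary carbon) at the hydroxyl para to the ketone, which is the most acidic of the three and the only one not hydrogen-bonded to the carbonyl, so about one equivalent of DBU should form its phenoxide selectively.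

Step 6
Reactants: 9 3-[2,6-dihydroxy-4-(2-methylbut-3-yn-2-yloxy)-3-(3-methylbut-2-enyl)benzoyl]phenyl pivalate
Product: 10 3-[2,6-diacetoxy-4-(2-methylbut-3-yn-2-yloxy)-3-(3-methylbut-2-enyl)benzoyl]phenyl pivalate
Conditions: Ac2O (3 equiv), Et3N, DMAP (cat.), CH2Cl2, rt
Reagents that add atoms: acetic anhydride, CC(=O)OC(C)=O
Why: DMAP-catalysed acetylation caps the two remaining hydroxyls, both ortho to the ketone, so that after the sigmatropic shift the only free phenol next to the allene is the one released from the ether.

Step 7
Reactants: 10 3-[2,6-diacetoxy-4-(2-methylbut-3-yn-2-yloxy)-3-(3-methylbut-2-enyl)benzoyl]phenyl pivalate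
Product: 14 5,7-diacetoxy-2,2-dimethyl-8-(3-methylbut-2-enyl)-6-[3-(pivaloyloxy)benzoyl]-2H-chromene, via allenyl cyclohexadienone 11 (not isolated), via ortho-allenyl phenol 12 (not isolated), via ortho-quinone methide 13 (not isolated)
Conditions: xylenes (degassed), 140 °C
Reagents that add atoms: none
Why: Heating triggers the aryl propargyl ether Claisen rearrangement, a [3,3] shift that breaks the O–CMe2 bond and joins the alkyne terminus to C4a (the only unsubstituted ring carbon) to give allenyl dienone 11, which enolises to allenyl phenol 12; a 1,5-hydrogen shift from the new phenolic OH to the central allene carbon then gives the (Z)-ortho-quinone methide 13, and oxa-6π electrocyclisation forms O1–C2. The closest known reaction type is the thermal conversion of aryl 1,1-dimethylpropargyl ethers into 2,2-dimethyl-2H-chromenes, which the geminal methyl groups accelerate. The pyran ring closes by thermally allowed disrotatory 6π electrocyclisation of the 1-oxatriene in 13, so the net new skeletal bond is C4a–C4 and the ether oxygen returns to the quaternary carbon. No stereocentre is formed, because C2 carries two methyl groups. Two selectivities are needed: the site of the shift, secured because migration to the prenyl-bearing C8 gives a dienone that cannot enolise and reverts to the ether, and the identity of the oxygen that closes the ring, secured because the oxygens at C5 and C7 are acetylated and the phenol released from the ether is the only hydroxyl next to the allene.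

Step 8
Reactants: 14 5,7-diacetoxy-2,2-dimethyl-8-(3-methylbut-2-enyl)-6-[3-(pivaloyloxy)benzoyl]-2H-chromene
Product: 15 (5,7-dihydroxy-2,2-dimethyl-8-(3-methylbut-2-enyl)-2H-chromen-6-yl)(3-hydroxyphenyl)methanone (CNP0424359.0)
Conditions: K2CO3 (4 equiv), MeOH/THF, argon, rt to 40 °C; then 1 M HCl
Reagents that add atoms: none
Why: Base-mediated transesterification (methanolysis) of the three aryl esters, whose phenoxide leaving groups make them far more labile than anything else present, while the chromene, the prenyl group and the diaryl ketone should be inert to carbonate in methanol.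

**Compound list**

1 | 3-hydroxybenzoic acid | OC(=O)c1cccc(O)c1 | starting material
2 | 3-(pivaloyloxy)benzoic acid | CC(C)(C)C(=O)Oc1cccc(c1)C(O)=O | intermediate
3 | 3-(pivaloyloxy)benzoyl chloride | CC(C)(C)C(=O)Oc1cccc(c1)C(Cl)=O | intermediate
4 | phloroglucinol | Oc1cc(O)cc(O)c1 | starting material
5 | 3-(2,4,6-trihydroxybenzoyl)phenyl pivalate | CC(C)(C)C(=O)Oc1cccc(c1)C(=O)c1c(O)cc(O)cc1O | intermediate
6 | prenyl bromide (1-bromo-3-methylbut-2-ene) | CC(C)=CCBr | starting material
7 | 3-[2,4,6-trihydroxy-3-(3-methylbut-2-enyl)benzoyl]phenyl pivalate | CC(C)=CCc1c(O)cc(O)c(C(=O)c2cccc(OC(=O)C(C)(C)C)c2)c1O | intermediate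
8 | 3-chloro-3-methylbut-1-yne | CC(C)(Cl)C#C | starting material
9 | 3-[2,6-dihydroxy-4-(2-methylbut-3-yn-2-yloxy)-3-(3-methylbut-2-enyl)benzoyl]phenyl pivalate | CC(C)=CCc1c(O)c(C(=O)c2cccc(OC(=O)C(C)(C)C)c2)c(O)cc1OC(C)(C)C#C | intermediate
10 | 3-[2,6-diacetoxy-4-(2-methylbut-3-yn-2-yloxy)-3-(3-methylbut-2-enyl)benzoyl]phenyl pivalate | CC(C)=CCc1c(OC(C)=O)c(C(=O)c2cccc(OC(=O)C(C)(C)C)c2)c(OC(C)=O)cc1OC(C)(C)C#C | intermediate
11 | allenyl cyclohexadienone from the [3,3] shift (ketone at the former ether carbon; adjacent sp3 CH bearing the 3-methylbuta-1,2-dienyl group; racemic, transient) | O=C1C(C=C=C(C)C)C(OC(C)=O)=C(C(=O)c2cccc(OC(=O)C(C)(C)C)c2)C(OC(C)=O)=C1CC=C(C)C | intermediate (not isolated)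
12 | 3-[2,6-diacetoxy-4-hydroxy-5-(3-methylbuta-1,2-dienyl)-3-(3-methylbut-2-enyl)benzoyl]phenyl pivalate (ortho-allenyl phenol) | CC(C)=CCc1c(O)c(C=C=C(C)C)c(OC(C)=O)c(C(=O)c2cccc(OC(=O)C(C)(C)C)c2)c1OC(C)=O | intermediate (not isolated)
13 | (Z)-ortho-quinone methide (ring ketone at the former ether carbon; exocyclic 3-methylbut-2-enylidene on the neighbouring carbon, syn to the ketone) | O=C1/C(=C\C=C(C)C)C(OC(C)=O)=C(C(=O)c2cccc(OC(=O)C(C)(C)C)c2)C(OC(C)=O)=C1CC=C(C)C | intermediate (not isolated)
14 | 5,7-diacetoxy-2,2-dimethyl-8-(3-methylbut-2-enyl)-6-[3-(pivaloyloxy)benzoyl]-2H-chromene | CC(C)=CCc1c(OC(C)=O)c(C(=O)c2cccc(OC(=O)C(C)(C)C)c2)c(OC(C)=O)c2C=CC(C)(C)Oc12 | intermediate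
15 | (5,7-dihydroxy-2,2-dimethyl-8-(3-methylbut-2-enyl)-2H-chromen-6-yl)(3-hydroxyphenyl)methanone | CC(C)=CCc1c(O)c(C(=O)c2cccc(O)c2)c(O)c2c1OC(C)(C)C=C2 | target

**Step count**

Total steps: 8. Longest linear sequence: 8 steps (1 to 15, steps 1 to 8).

**Steps most likely to fail**

Step 7. The sigmatropic shift may go to the prenyl-bearing carbon, and the non-enolisable allenyl dienone formed there may be trapped by intramolecular Diels–Alder reaction before it reverts. Prolonged heating may also degrade the esters. Fallback: setting out from 10, π-acid catalysis with Ph3PAuNTf2 (cat.) in CH2Cl2 at rt should activate the alkyne for 6-endo-dig intramolecular hydroarylation by C4a. This forms the same C4a–C4 bond without the ether oxygen ever leaving its carbon and returns to the route at 14. No new compound is made.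

Step 5. Ether formation at a hydroxyl flanked by the prenyl group may be slow, which would allow alkylation of a hydroxyl ortho to the ketone or double etherification. Fallback: setting out from 7, condensation with 3-methylbut-2-enal (ethylenediammonium diacetate cat., toluene, 100 °C) should build the pyran directly. The sequence is Knoevenagel-type addition at the one free ring carbon, loss of water to an ortho-quinone methide, and oxa-6π closure. The product is [5,7-dihydroxy-2,2-dimethyl-8-(3-methylbut-2-enyl)-2H-chromen-6-yl][3-(pivaloyloxy)phenyl]methanone F1. The oxygen is not fixed in this variant, so separation from the isomer closed onto the oxygen ortho to the ketone is part of the plan. Methanolysis of F1 under the conditions of step 8 returns to the route at 15.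

Step 4. Over-alkylation to the diprenyl compound and O-prenylation may erode the mono-C-prenylation. Fallback: setting out from 5, copper-catalysed etherification with 8 (CuCl2·2H2O cat., DBU, MeCN, 0 °C) at the unhindered hydroxyl para to the ketone should give 3-[2,6-dihydroxy-4-(2-methylbut-3-yn-2-yloxy)benzoyl]phenyl pivalate F2. Semihydrogenation (H2, Pd/CaCO3 poisoned with Pb(OAc)2, quinoline, EtOAc, rt) should give the 1,1-dimethylallyl ether 3-[2,6-dihydroxy-4-(2-methylbut-3-en-2-yloxy)benzoyl]phenyl pivalate F3. Aromatic Claisen rearrangement of F3 (toluene, 110 °C) transfers the allyl unit with inversion to the ortho carbon as exactly one prenyl group and returns to the route at 7.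

**Further compounds**

F0 | step 7 | none | none
F1 | step 5 | [5,7-dihydroxy-2,2-dimethyl-8-(3-methylbut-2-enyl)-2H-chromen-6-yl][3-(pivaloyloxy)phenyl]methanone | CC(C)=CCc1c(O)c(C(=O)c2cccc(OC(=O)C(C)(C)C)c2)c(O)c2C=CC(C)(C)Oc12
F2 | step 4 | 3-[2,6-dihydroxy-4-(2-methylbut-3-yn-2-yloxy)benzoyl]phenyl pivalate | CC(C)(C)C(=O)Oc1cccc(c1)C(=O)c1c(O)cc(OC(C)(C)C#C)cc1O
F3 | step 4 | 3-[2,6-dihydroxy-4-(2-methylbut-3-en-2-yloxy)benzoyl]phenyl pivalate | CC(C)(C)C(=O)Oc1cccc(c1)C(=O)c1c(O)cc(OC(C)(C)C=C)cc1O
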